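The ratio to carry is a ratio of two logarithms. Count in decades how far each mirror image has fallen, then divide the left-handed decades by the right-handed ones. If both substrates meet the same catalyst and dissolved reagent, this selectivity factor stays constant along a run.

common to all: left-handed substrate 0.60 M; right-handed substrate 0.60 M; catalyst 12 mM; added ligand 25 mM
- epsilon: solid reagent 0.55 M; run made earlier
- alpha: solid reagent 2.7 M; run made earlier
- north: solid reagent 1.80 M; time 2.0 h
- north-east: solid reagent 0.500 M; time 2.0 h

| run | time / min | left-handed product / % | right-handed product / % |
|---|---|---|---|
| epsilon | 6.00 | 7.3 | 4.1 |
| epsilon | 12.0 | 16.6 | 9.9 |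
| epsilon | 25.0 | 26.1 | 15.9 |
| epsilon | 40.0 | 28.0 | 16.3 |
| epsilon | 80.0 | 28.6 | 17.7 |
| alpha | 6.00 | 7.1 | 3.6 |
| alpha | 12.0 | 16.5 | 9.2 |
| alpha | 25.0 | 30.7 | 18.8 |
| alpha | 40.0 | 40.5 | 27.1 |
| alpha | 80.0 | 48.6 | 41.9 |

(each reading ± 0.5 percentage points)

- catalyst is single-handed; left-handed substrate and right-handed substrate are mirror images of each other, charged as a racemate, each of them at the stated concentration
- as a solid, counted per litre of solution: solid reagent
- at the start none of the solid reagent is in solution
- an excess is the difference of the two amounts in percent of their sum
- an excess is below zero if the other one leads

- which of the two ends with the higher excess of left-handed product over right-handed product in the product ("neither" if they lie within 2 percentage points) (north / north-east / neither)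
- excess of left-handed product over right-handed product in the product at the end, north
- excess of left-handed product over right-handed product in the product at the end, north-east

Take the inputs in turn. Time comes first: epsilon's products moved 0.6 percentage points and 1.4 points between 40.0 min and 80.0 min. Their total at 80.0 min, 0.556 M, matches epsilon's 0.55 M of solid reagent, one to one. Catalyst and added ligand are charged alike throughout, so they need no correction.

The solid reagent is the limiting reagent in north-east, allowing a conversion of 41.7%. North holds 1.80 M, more than the 1.20 M of substrate, so you follow alpha. Alpha's right-handed substrate fell 0.790 decades by 80.0 min, which at that pace makes 1.19 decades in north.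

Now try the factor at 2 and 3. North's excess barely changes, 3.13% against 3.36%. The early excess, (s−1)/(s+1) for a factor s, goes from 33.3% to 50.0%, so north-east needs the factor well.

Epsilon's last reading gives 1.94, the left-handed decades lost per right-handed decade; alpha's gives 1.96. My line for north-east runs from 32.0% at no conversion to epsilon's 23.5% at 46.3%, giving 24.3%. For north I get 3.09%.

The forecast chose north-east, with 3% for north and 25% for north-east, calling the latter “reagent-limited at 41.7% conversion”.

The flask gives north-east, with 2.86% for north and 25.2% for north-east, so the forecast held.

    catalyst + added ligand ⇌ idle complex, settled at all times (K = 33.4 /M)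
    partner + catalyst + left-handed substrate → catalyst + left-handed product (k = 0.502 /M²/s)
    partner + catalyst + right-handed substrate → catalyst + right-handed product (k = 0.254 /M²/s)
    solid reagent ⇌ partner, rate k4*(cs4 - [partner]) while solid is left; crystals form when [partner] > cs4 (solubility = 0.240 M, k = 0.00802 /s)

In north-east, the 69% of right-handed substrate left, raised to the factor, gives 48.7% for the left-handed substrate, and the flask has 48%. A neighbouring flask is north-east with 0.12 M of solid reagent. It allows a conversion of 10.0%, where the line reads 30.2%. Its 93% of right-handed substrate left gives 86.9% for the left-handed substrate, and the flask has 87%. Its excess is 31.3%.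

(The runs were generated by integration with constants of no real substance.)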